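**Assumption:** Locants C1–C15 are route locants: C6 = lactone O–CH, C7 = ring-fusion CH, C8 = angelate carbinol, C1 = free carbinol, C3 = acetate carbinol, C4 bears C15H2O, C10 bears C14H3, C11=C13 is the exo-methylene, C12 the lactone C=O. Boronate 3 is taken as purchasable and DMDO as a freshly prepared acetone solution.

## Retrosynthetic overview

1. Target ⇐ desilylation and Evans–Tishchenko reduction of the macrocyclic β-hydroxy enone 19; this one reduction sets C1 and delivers the C3 acetate.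
2. 19 ⇐ intramolecular boron aldol (C2–C3) of keto-aldehyde 17; the ten-membered ring is formed last.
3. 17 ⇐ bromobutenolide 9 + Z-keto-enal 11 (allylzinc addition, C7–C8, sets C7 and C8), then angelate.
4. 9 ⇐ lactone 6 ⇐ oxidative ring-opening of the 3-substituted furan 2 to a Z-enedial, then regio- and enantioselective allylboration–lactonisation (C6–C7, sets C6); 11 ⇐ oxidative ring-opening of 2,3-dimethylfuran.
5. Ring order: γ-lactone (step 2), then the ten-membered carbocycle (step 9); both Z-alkenes are the former C3–C4 bonds of the two furans.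

## Route

Step 1
Reactants: 1 furan-3-ylmethanol
Product: 2 tert-butyl(furan-3-ylmethoxy)dimethylsilane
Conditions: TBSCl, imidazole, DMF, rt
Reagents that add atoms: TBSCl CC(C)(C)[Si](C)(C)Cl
Why: Imidazole-mediated silyl ether formation masks the only hydroxyl so that it survives the later oxidation, organozinc and acylation steps, and no stereocentre is involved.

Step 2
Reactants: 2 tert-butyl(furan-3-ylmethoxy)dimethylsilane; 3 ethyl 2-[(4,4,5,5-tetramethyl-1,3,2-dioxaborolan-2-yl)methyl]prop-2-enoate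
Product: 6 (2Z)-2-({[tert-butyl(dimethyl)silyl]oxy}methyl)-3-[(2R)-4-methylidene-5-oxooxolan-2-yl]prop-2-enal, via Z-enedial 4 (not isolated), via boron alkoxide 5 (not isolated)
Conditions: DMDO, acetone, −78 → −30 °C, solvent switch to toluene below −20 °C; then 3 (1.0 equiv), (R)-TRIP phosphoric acid (5 mol%), 4 Å MS, −30 → 0 °C, then 40 °C
Reagents that add atoms: dimethyldioxirane CC1(C)OO1
Why: Proposed new method: dioxirane epoxidation and ring-opening of the furan (the known furan to cis-enedione oxidation) destroys the aromatic ring and gives enedial 4 with ring-enforced Z geometry, after which a chiral-phosphoric-acid-catalysed allylboration (closest precedents: Antilla allylboration of enals and Hall allylboration–lactonisation with 2-alkoxycarbonyl allylboronates) should attack only the unhindered C6 aldehyde, because the C3 aldehyde sits on the fully substituted alkene carbon next to CH2OTBS, on its re face in the catalyst-organised chair transition state to set C6, and the boron alkoxide 5 then closes onto the ethyl ester to form the γ-lactone.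

Step 3
Reactants: 6 (2Z)-2-({[tert-butyl(dimethyl)silyl]oxy}methyl)-3-[(2R)-4-methylidene-5-oxooxolan-2-yl]prop-2-enal
Product: 7 (5R)-5-[(1Z)-2-({[tert-butyl(dimethyl)silyl]oxy}methyl)-3,3-dimethoxyprop-1-en-1-yl]-3-methylideneoxolan-2-one
Conditions: MeOSiMe3 (2.2 equiv), TMSOTf (2 mol%), CH2Cl2, −78 °C
Reagents that add atoms: methoxytrimethylsilane CO[Si](C)(C)C
Why: Noyori acetalisation under aprotic conditions at low temperature masks the C3 enal, which would otherwise be allylated intramolecularly in step 6, without touching the silyl ether or the exo-methylene lactone, and no stereocentre changes.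

Step 4
Reactants: 7 (5R)-5-[(1Z)-2-({[tert-butyl(dimethyl)silyl]oxy}methyl)-3,3-dimethoxyprop-1-en-1-yl]-3-methylideneoxolan-2-one
Product: 9 (5S)-3-(bromomethyl)-5-[(1Z)-2-({[tert-butyl(dimethyl)silyl]oxy}methyl)-3,3-dimethoxyprop-1-en-1-yl]furan-2(5H)-one, via dibromide 8 (not isolated)
Conditions: Br2 (1.05 equiv), CH2Cl2, −20 °C; then Et3N, 0 °C
Reagents that add atoms: bromine BrBr
Why: Bromine addition to the exo-methylene (the trisubstituted alkene is deactivated by three allylic C–O bonds) followed by amine-mediated dehydrobromination toward C7–H gives the conjugated 3-(bromomethyl)butenolide, the established dibromination–dehydrobromination route, with C6 untouched (the descriptor changes only through ligand priorities) provided the base contact is short.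

Step 5
Reactants: 10 2,3-dimethylfuran
Product: 11 (2Z)-3-methyl-4-oxopent-2-enal
Conditions: DMDO, acetone, −78 → −30 °C; concentrate at 0 °C, use at once
Reagents that add atoms: dimethyldioxirane CC1(C)OO1
Why: Dioxirane oxidative ring-opening of the 2,3-dialkylfuran (furan to cis-enedione oxidation) breaks the aromatic ring and gives the keto-enal whose Z geometry is inherited from the ring and whose two termini are already differentiated as aldehyde and methyl ketone.

Step 6
Reactants: 9 (5S)-3-(bromomethyl)-5-[(1Z)-2-({[tert-butyl(dimethyl)silyl]oxy}methyl)-3,3-dimethoxyprop-1-en-1-yl]furan-2(5H)-one; 11 (2Z)-3-methyl-4-oxopent-2-enal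
Product: 13 (4S,5S)-5-[(1Z)-2-({[tert-butyl(dimethyl)silyl]oxy}methyl)-3,3-dimethoxyprop-1-en-1-yl]-4-[(1R,2Z)-1-hydroxy-3-methyl-4-oxopent-2-en-1-yl]-3-methylideneoxolan-2-one, via allylzinc bromide 12 (not isolated)
Conditions: 9, Zn dust, LiCl, THF, 0 °C, decant from Zn; then 11 (1.5 equiv), −78 → −20 °C; aq NH4Cl
Reagents that add atoms: none
Why: Barbier-type carbonyl allylation with a preformed allylzinc (so that zinc metal never meets the reducible ene-dicarbonyl 11) adds through C7 to the aldehyde rather than the ketone via a Zimmerman–Traxler chair on the face anti to the C6 alkenyl group, and because C6 is trans to the CH2Zn carbon this gives the 6,7-trans and 7,8-anti relationships (sets C7 and C8) while regenerating the exo-methylene lactone, as precedented for optically active 3-(bromomethyl)butenolides.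

Step 7
Reactants: 13 (4S,5S)-5-[(1Z)-2-({[tert-butyl(dimethyl)silyl]oxy}methyl)-3,3-dimethoxyprop-1-en-1-yl]-4-[(1R,2Z)-1-hydroxy-3-methyl-4-oxopent-2-en-1-yl]-3-methylideneoxolan-2-one; 14 angelic acid [(2Z)-2-methylbut-2-enoic acid]
Product: 16 (1R,2Z)-1-[(2S,3R)-2-[(1Z)-2-({[tert-butyl(dimethyl)silyl]oxy}methyl)-3,3-dimethoxyprop-1-en-1-yl]-4-methylidene-5-oxooxolan-3-yl]-3-methyl-4-oxopent-2-en-1-yl (2Z)-2-methylbut-2-enoate, via mixed anhydride 15 (not isolated)
Conditions: 14, 2,4,6-trichlorobenzoyl chloride, Et3N, toluene, rt; then 13, DMAP (0.2 equiv), 0 °C → rt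
Reagents that add atoms: none
Why: Yamaguchi esterification acylates the only free hydroxyl under basic conditions, so the γ-hydroxy Z-enone cannot cyclodehydrate back to a furan and the lactone can no longer migrate to O8, and the mixed-anhydride protocol is the standard way to install an angelate without isomerisation to the tiglate.

Step 8
Reactants: 16 (1R,2Z)-1-[(2S,3R)-2-[(1Z)-2-({[tert-butyl(dimethyl)silyl]oxy}methyl)-3,3-dimethoxyprop-1-en-1-yl]-4-methylidene-5-oxooxolan-3-yl]-3-methyl-4-oxopent-2-en-1-yl (2Z)-2-methylbut-2-enoate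
Product: 17 (1R,2Z)-1-[(2S,3R)-2-[(1Z)-2-({[tert-butyl(dimethyl)silyl]oxy}methyl)-3-oxoprop-1-en-1-yl]-4-methylidene-5-oxooxolan-3-yl]-3-methyl-4-oxopent-2-en-1-yl (2Z)-2-methylbut-2-enoate
Conditions: PPTS (cat.), acetone/H2O (10:1), rt
Reagents that add atoms: water O
Why: Mild acid-catalysed acetal hydrolysis liberates the conjugated aldehyde, since an allylic dimethyl acetal cleaves far faster than the primary silyl ether or the esters, and no stereocentre is affected.

Step 9
Reactants: 17 (1R,2Z)-1-[(2S,3R)-2-[(1Z)-2-({[tert-butyl(dimethyl)silyl]oxy}methyl)-3-oxoprop-1-en-1-yl]-4-methylidene-5-oxooxolan-3-yl]-3-methyl-4-oxopent-2-en-1-yl (2Z)-2-methylbut-2-enoate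
Product: 19 (3S,6S,7R,8R)-8-angeloyloxy-15-{[tert-butyl(dimethyl)silyl]oxy}-3-hydroxy-1-oxogermacra-4Z,9Z,11(13)-trien-12,6-olide (route locants), via boron enolate 18 (not isolated)
Conditions: Ipc2BCl (whichever enantiomer gives 19), Et3N, Et2O, slow addition of 17 to 0.002 M, −78 → −20 °C; then MeOH, pH 7 buffer, H2O2, 0 °C
Reagents that add atoms: none
Why: Proposed new method: the methyl ketone is the only enolisable carbonyl (aldehyde and lactone have no α-hydrogen), so Paterson enolisation followed by an intramolecular boron aldol addition under high dilution should close the ten-membered ring, the two Z-alkenes and the trans-lactone pre-folding the chain, with the Ipc ligands directing attack on the si face of the aldehyde to set C3 (closest precedents: Paterson reagent-controlled methyl ketone aldols and Danishefsky-type macroaldolisation).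

Step 10
Reactants: 19 (3S,6S,7R,8R)-8-angeloyloxy-15-{[tert-butyl(dimethyl)silyl]oxy}-3-hydroxy-1-oxogermacra-4Z,9Z,11(13)-trien-12,6-olide; 20 acetaldehyde
Product: 22 (1S,3S,6S,7S,8R)-3-acetoxy-8-angeloyloxy-15-{[tert-butyl(dimethyl)silyl]oxy}-1-hydroxygermacra-4Z,9Z,11(13)-trien-12,6-olide (route locants), via hemiacetal 21 (not isolated)
Conditions: CH3CHO (6 equiv), SmI2 (30 mol%), THF, −10 °C
Reagents that add atoms: none
Why: In the Evans–Tishchenko reduction the C3 hydroxyl forms a hemiacetal with acetaldehyde and delivers its hydride intramolecularly to the C1 ketone through a samarium-bridged chair, giving the 1,3-anti diol (sets C1) with the acetyl group on O3 and the C1 hydroxyl free, so no separate acetylation or hydroxyl differentiation is needed.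

Step 11
Reactants: 22 (1S,3S,6S,7S,8R)-3-acetoxy-8-angeloyloxy-15-{[tert-butyl(dimethyl)silyl]oxy}-1-hydroxygermacra-4Z,9Z,11(13)-trien-12,6-olide
Product: 23 CNP0153210.4 [(1S,3S,6S,7S,8R)-3-acetoxy-8-angeloyloxy-1,15-dihydroxygermacra-4Z,9Z,11(13)-trien-12,6-olide (route locants)]
Conditions: HF·pyridine, pyridine, THF, 0 °C
Reagents that add atoms: none
Why: Buffered fluoride desilylation removes the primary silyl ether without acyl migration, ester cleavage or conjugate addition to the α-methylene lactone, and no stereocentre is touched.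

## Compound list

1 | furan-3-ylmethanol | OCc1ccoc1 | starting material
2 | tert-butyl(furan-3-ylmethoxy)dimethylsilane | CC(C)(C)[Si](C)(C)OCc1ccoc1 | intermediate
3 | ethyl 2-[(4,4,5,5-tetramethyl-1,3,2-dioxaborolan-2-yl)methyl]prop-2-enoate | C=C(CB1OC(C)(C)C(C)(C)O1)C(=O)OCC | starting material
4 | (2Z)-2-({[tert-butyl(dimethyl)silyl]oxy}methyl)but-2-enedial | O=C/C=C(/CO[Si](C)(C)C(C)(C)C)C=O | intermediate
5 | pinacol borate of ethyl (4R,5Z)-6-({[tert-butyl(dimethyl)silyl]oxy}methyl)-4-hydroxy-2-methylidene-7-oxohept-5-enoate | CCOC(=O)C(=C)C[C@@H](OB1OC(C)(C)C(C)(C)O1)/C=C(/CO[Si](C)(C)C(C)(C)C)C=O | intermediate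
6 | (2Z)-2-({[tert-butyl(dimethyl)silyl]oxy}methyl)-3-[(2R)-4-methylidene-5-oxooxolan-2-yl]prop-2-enal | C=C1C(=O)O[C@@H](/C=C(/CO[Si](C)(C)C(C)(C)C)C=O)C1 | intermediate
7 | (5R)-5-[(1Z)-2-({[tert-butyl(dimethyl)silyl]oxy}methyl)-3,3-dimethoxyprop-1-en-1-yl]-3-methylideneoxolan-2-one | C=C1C(=O)O[C@@H](/C=C(/CO[Si](C)(C)C(C)(C)C)C(OC)OC)C1 | intermediate
8 | (5R)-3-bromo-3-(bromomethyl)-5-[(1Z)-2-({[tert-butyl(dimethyl)silyl]oxy}methyl)-3,3-dimethoxyprop-1-en-1-yl]oxolan-2-one (C3 epimers) | O=C1O[C@@H](/C=C(/CO[Si](C)(C)C(C)(C)C)C(OC)OC)CC1(Br)CBr | intermediate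
9 | (5S)-3-(bromomethyl)-5-[(1Z)-2-({[tert-butyl(dimethyl)silyl]oxy}methyl)-3,3-dimethoxyprop-1-en-1-yl]furan-2(5H)-one | O=C1O[C@@H](/C=C(/CO[Si](C)(C)C(C)(C)C)C(OC)OC)C=C1CBr | intermediate
10 | 2,3-dimethylfuran | Cc1occc1C | starting material
11 | (2Z)-3-methyl-4-oxopent-2-enal | CC(=O)/C(C)=C\C=O | intermediate
12 | allylzinc bromide from 9 ({[(5S)-2-oxo-5-alkenyl-2,5-dihydrofuran-3-yl]methyl}zinc bromide) | O=C1O[C@@H](/C=C(/CO[Si](C)(C)C(C)(C)C)C(OC)OC)C=C1C[Zn]Br | intermediate
13 | (4S,5S)-5-[(1Z)-2-({[tert-butyl(dimethyl)silyl]oxy}methyl)-3,3-dimethoxyprop-1-en-1-yl]-4-[(1R,2Z)-1-hydroxy-3-methyl-4-oxopent-2-en-1-yl]-3-methylideneoxolan-2-one | C=C1C(=O)O[C@@H](/C=C(/CO[Si](C)(C)C(C)(C)C)C(OC)OC)[C@@H]1[C@H](O)/C=C(/C)C(C)=O | intermediate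
14 | angelic acid, (2Z)-2-methylbut-2-enoic acid | C/C=C(/C)C(=O)O | starting material
15 | (2Z)-2-methylbut-2-enoic 2,4,6-trichlorobenzoic anhydride | C/C=C(/C)C(=O)OC(=O)c1c(Cl)cc(Cl)cc1Cl | intermediate
16 | (1R,2Z)-1-[(2S,3R)-2-[(1Z)-2-({[tert-butyl(dimethyl)silyl]oxy}methyl)-3,3-dimethoxyprop-1-en-1-yl]-4-methylidene-5-oxooxolan-3-yl]-3-methyl-4-oxopent-2-en-1-yl (2Z)-2-methylbut-2-enoate | C=C1C(=O)O[C@@H](/C=C(/CO[Si](C)(C)C(C)(C)C)C(OC)OC)[C@@H]1[C@H](OC(=O)/C(C)=C\C)/C=C(/C)C(C)=O | intermediate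
17 | (1R,2Z)-1-[(2S,3R)-2-[(1Z)-2-({[tert-butyl(dimethyl)silyl]oxy}methyl)-3-oxoprop-1-en-1-yl]-4-methylidene-5-oxooxolan-3-yl]-3-methyl-4-oxopent-2-en-1-yl (2Z)-2-methylbut-2-enoate | C=C1C(=O)O[C@@H](/C=C(/CO[Si](C)(C)C(C)(C)C)C=O)[C@@H]1[C@H](OC(=O)/C(C)=C\C)/C=C(/C)C(C)=O | intermediate
18 | diisopinocampheylboron enolate of the methyl ketone of 17 (stereocentres of 17 unchanged; hand of the Ipc ligands not drawn) | C=C1C(=O)O[C@@H](/C=C(/CO[Si](C)(C)C(C)(C)C)C=O)[C@@H]1[C@H](OC(=O)/C(C)=C\C)/C=C(/C)C(=C)OB(C1CC2CC(C2(C)C)C1C)C1CC2CC(C2(C)C)C1C | intermediate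
19 | (3S,6S,7R,8R)-8-angeloyloxy-15-{[tert-butyl(dimethyl)silyl]oxy}-3-hydroxy-1-oxogermacra-4Z,9Z,11(13)-trien-12,6-olide (route locants) | C=C1C(=O)O[C@H]2/C=C(/CO[Si](C)(C)C(C)(C)C)[C@@H](O)CC(=O)/C(C)=C\[C@@H](OC(=O)/C(C)=C\C)[C@H]12 | intermediate
20 | acetaldehyde | CC=O | starting material
21 | O3-(1-hydroxyethyl) hemiacetal of 19 | C=C1C(=O)O[C@H]2/C=C(/CO[Si](C)(C)C(C)(C)C)[C@@H](OC(C)O)CC(=O)/C(C)=C\[C@@H](OC(=O)/C(C)=C\C)[C@H]12 | intermediate
22 | (1S,3S,6S,7S,8R)-3-acetoxy-8-angeloyloxy-15-{[tert-butyl(dimethyl)silyl]oxy}-1-hydroxygermacra-4Z,9Z,11(13)-trien-12,6-olide (route locants) | C=C1C(=O)O[C@H]2/C=C(/CO[Si](C)(C)C(C)(C)C)[C@@H](OC(C)=O)C[C@H](O)/C(C)=C\[C@@H](OC(=O)/C(C)=C\C)[C@H]12 | intermediate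
23 | CNP0153210.4, (1S,3S,6S,7S,8R)-3-acetoxy-8-angeloyloxy-1,15-dihydroxygermacra-4Z,9Z,11(13)-trien-12,6-olide (route locants) | C=C1C(=O)O[C@H]2/C=C(/CO)[C@@H](OC(C)=O)C[C@H](O)/C(C)=C\[C@@H](OC(=O)/C(C)=C\C)[C@H]12 | target

## Step count and risks

Total step count: 11. Longest linear sequence: 10 (steps 1–4 and 6–11; step 5 is a one-step side branch).

The three steps most likely to fail:

**Step 2** (regio- and enantioselective mono-allylboration of the sensitive Z-enedial). Fallback, setting out from 2 and coming back at 6: the two termini are differentiated by oxidation level instead of by sterics. Sensitised photooxygenation of 2 in the presence of i-Pr2NEt gives 4-({[tert-butyl(dimethyl)silyl]oxy}methyl)-5-hydroxyfuran-2(5H)-one F1. NaBH4 reduction with relactonisation gives 4-({[tert-butyl(dimethyl)silyl]oxy}methyl)furan-2(5H)-one F2. DIBAL-H at −78 °C gives 4-({[tert-butyl(dimethyl)silyl]oxy}methyl)-2,5-dihydrofuran-2-ol F3, in which only C6 is at the aldehyde level. The same (R)-TRIP-catalysed allylboration with 3 and lactonisation gives (5R)-5-[(1E)-3-hydroxy-2-({[tert-butyl(dimethyl)silyl]oxy}methyl)prop-1-en-1-yl]-3-methylideneoxolan-2-one F4. MnO2 oxidation of the primary allylic alcohol returns 6.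

**Step 9** (ten-membered ring closure by boron aldol). Fallback, setting out from 16 and coming back at 19: the ring is closed reductively by a Reformatsky-type reaction. Kinetic silylation (LiN(SiMe3)2, TMSCl, THF, −78 °C) gives the trimethylsilyl enol ether of 16 F5. NBS gives the bromomethyl ketone of 16 F6. Acetal hydrolysis as in step 8 gives the bromomethyl ketone aldehyde F7. SmI2 in THF at −78 °C under high dilution generates the samarium enolate, which adds to the aldehyde to give 19. C3 is then set by the ring and not by the reagent, so the epimers must be separated.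

**Step 10** (Evans–Tishchenko inside the ring, which needs a chair that the macrocycle may not allow). Fallback, setting out from 19 and coming back at 22: acetylation and reduction are separated. Ac2O and pyridine at −20 °C give the 3-acetoxy-1-ketone F8. Reagent-controlled reduction with (R)-2-methyl-CBS-oxazaborolidine and catecholborane at −78 °C, with the alkenyl group as the large substituent, gives the 1S alcohol 22.

## Further compounds

F1 | step 2 | 4-({[tert-butyl(dimethyl)silyl]oxy}methyl)-5-hydroxyfuran-2(5H)-one | O=C1C=C(CO[Si](C)(C)C(C)(C)C)C(O)O1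
F2 | step 2 | 4-({[tert-butyl(dimethyl)silyl]oxy}methyl)furan-2(5H)-one | O=C1C=C(CO[Si](C)(C)C(C)(C)C)CO1
F3 | step 2 | 4-({[tert-butyl(dimethyl)silyl]oxy}methyl)-2,5-dihydrofuran-2-ol | OC1C=C(CO[Si](C)(C)C(C)(C)C)CO1
F4 | step 2 | (5R)-5-[(1E)-3-hydroxy-2-({[tert-butyl(dimethyl)silyl]oxy}methyl)prop-1-en-1-yl]-3-methylideneoxolan-2-one | C=C1C(=O)O[C@@H](/C=C(/CO[Si](C)(C)C(C)(C)C)CO)C1
F5 | step 9 | trimethylsilyl enol ether of the methyl ketone of 16 | C=C1C(=O)O[C@@H](/C=C(/CO[Si](C)(C)C(C)(C)C)C(OC)OC)[C@@H]1[C@H](OC(=O)/C(C)=C\C)/C=C(/C)C(=C)O[Si](C)(C)C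
F6 | step 9 | bromomethyl ketone analogue of 16 | C=C1C(=O)O[C@@H](/C=C(/CO[Si](C)(C)C(C)(C)C)C(OC)OC)[C@@H]1[C@H](OC(=O)/C(C)=C\C)/C=C(/C)C(=O)CBr
F7 | step 9 | bromomethyl ketone analogue of 17 | C=C1C(=O)O[C@@H](/C=C(/CO[Si](C)(C)C(C)(C)C)C=O)[C@@H]1[C@H](OC(=O)/C(C)=C\C)/C=C(/C)C(=O)CBr
F8 | step 10 | 3-O-acetate of 19 | C=C1C(=O)O[C@H]2/C=C(/CO[Si](C)(C)C(C)(C)C)[C@@H](OC(C)=O)CC(=O)/C(C)=C\[C@@H](OC(=O)/C(C)=C\C)[C@H]12
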